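The ten-membered carbocycle is closed last, at the bond between the ketone carbon (C1) and the methyl-bearing oxolane carbon (C10), by an N-heterocyclic-carbene-catalysed decarboxylative radical acylation. The C1 aldehyde becomes a Breslow-type enolate that reduces the N-acyloxyphthalimide on C10, and the ketyl/tertiary α-oxy radical pair collapses to the ketone. The step exploits the oxolane ring (O, C7, C8, C9, C10), whose 2,5-positions are bridged by the C1–C6 chain: only bonding cis to C6 is possible, so the planar C10 radical gives one configuration from either precursor epimer. The precursor is the complete spiro lactone–oxolane carrying epoxide, tiglate, aldehyde and redox-active ester.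

Key step: step 17

Remark on the chemistry: germacrane-type numbering is used (C1 ketone carbon; C2, C3 the CH2 groups; C4/C5 the epoxide carbons, C4 bearing a methyl; C6 the lactone CH–O; C7 the spiro carbon; C8 the tigloyloxy carbon; C9 the ring CH2; C10 the methyl-bearing oxolane carbon; C11=C13 the exocyclic alkene; C12 the lactone carbonyl). Compounds 8–11 and 15–21 are carried as both C10 epimers and are written without a descriptor there.

Step 1
Reactants: 1 ethyl glyoxylate; 2 2-methylpropene
Product: 3 ethyl (2S)-2-hydroxy-4-methylpent-4-enoate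
Conditions: (S)-BINOL (10 mol %), Ti(OiPr)2Cl2 (10 mol %), 4 Å MS, CH2Cl2, −30 °C
Reagents that add atoms: none
Why: Catalytic asymmetric glyoxylate–ene reaction; the (S)-BINOL–titanium Lewis acid binds the aldehyde and exposes one face to the ene, so C8 should form with S configuration.

Step 2
Reactants: 3 ethyl (2S)-2-hydroxy-4-methylpent-4-enoate
Product: 4 (2S)-2-hydroxy-N-methoxy-N,4-dimethylpent-4-enamide
Conditions: MeNH(OMe)·HCl, i-PrMgCl, THF, −20 to 0 °C
Reagents that add atoms: N,O-dimethylhydroxylamine hydrochloride, CNOC.Cl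
Why: Aminolysis of the ester by the magnesium amide (Weinreb amide formation); the magnesium alkoxide of the free hydroxyl protects the α-stereocentre from enolisation.

Step 3
Reactants: 4 (2S)-2-hydroxy-N-methoxy-N,4-dimethylpent-4-enamide
Product: 5 (4S)-4-hydroxy-6-methylhepta-1,6-dien-3-one
Conditions: CH2=CHMgBr (3 equiv), THF, −78 to 0 °C; cold aq. NH4Cl/AcOH quench
Reagents that add atoms: vinylmagnesium bromide, C=C[Mg]Br
Why: Weinreb ketone synthesis; the chelated tetrahedral adduct survives until quench, so one vinyl group is delivered and C8 is untouched.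

Step 4
Reactants: 5 (4S)-4-hydroxy-6-methylhepta-1,6-dien-3-one
Product: 6 (3S,4S)-3-ethynyl-6-methylhepta-1,6-diene-3,4-diol
Conditions: HC≡CMgBr (4 equiv), THF, −78 to −20 °C
Reagents that add atoms: ethynylmagnesium bromide, C#C[Mg]Br
Why: Chelation-controlled (Cram chelate) 1,2-addition of an alkynyl Grignard reagent; the C8 magnesium alkoxide binds the ketone oxygen and ethynyl attacks the face opposite the methallyl chain, setting C7.

Step 5
Reactants: 6 (3S,4S)-3-ethynyl-6-methylhepta-1,6-diene-3,4-diol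
Product: 7 (3S,4S)-3-ethynyl-3-hydroxy-6-methylhepta-1,6-dien-4-yl (2E)-2-methylbut-2-enoate
Conditions: tigloyl chloride, pyridine, DMAP (cat.), CH2Cl2, 0 °C
Reagents that add atoms: (2E)-2-methylbut-2-enoyl chloride, C/C=C(\C)C(=O)Cl
Why: Pyridine/DMAP acylation of the secondary alcohol; the tertiary propargylic hydroxyl is too hindered to react and the (E)-geometry of the acyl chloride is retained.

Step 6
Reactants: 7 mono-tiglate of diol 6
Product: 9 (2S,3S)-2-ethenyl-2-ethynyl-5-(hydroxymethyl)-5-methyloxolan-3-yl (2E)-2-methylbut-2-enoate, via epoxide 8 (not isolated)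
Conditions: mCPBA (1.05 equiv), NaHCO3, CH2Cl2, 0 °C; then CSA (10 mol %), rt
Reagents that add atoms: 3-chloroperoxybenzoic acid, O=C(OO)c1cccc(Cl)c1
Why: Prilezhaev epoxidation of the most electron-rich 1,1-disubstituted alkene, then acid-catalysed 5-exo-tet opening at the tertiary epoxide carbon by the C7 hydroxyl; C10 forms as both epimers, which is acceptable because it later passes through a planar radical.

Step 7
Reactants: 9 oxolane alcohol
Product: 10 (2S,3S)-5-({[tert-butyl(dimethyl)silyl]oxy}methyl)-2-ethenyl-2-ethynyl-5-methyloxolan-3-yl (2E)-2-methylbut-2-enoate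
Conditions: TBSCl, imidazole, DMF, rt
Reagents that add atoms: tert-butyldimethylsilyl chloride, CC(C)(C)[Si](C)(C)Cl
Why: Silylation of the primary alcohol, which keeps it from forming a lactol with the aldehyde made in step 8.

Step 8
Reactants: 10 silyl ether
Product: 11 (2S,3S)-5-({[tert-butyl(dimethyl)silyl]oxy}methyl)-2-ethynyl-2-formyl-5-methyloxolan-3-yl (2E)-2-methylbut-2-enoate
Conditions: OsO4 (2 mol %), NaIO4 (4 equiv), 2,6-lutidine, dioxane/H2O (3:1), rt
Reagents that add atoms: osmium tetroxide (oxygen carrier), O=[Os](=O)(=O)=O; sodium periodate (terminal oxygen source), [Na+].[O-][I](=O)(=O)=O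
Why: Lemieux–Johnson oxidation; the unconjugated monosubstituted alkene is dihydroxylated far faster than the conjugated trisubstituted tiglate or the alkyne, and periodate cleaves the diol to the C6 aldehyde.

Step 9
Reactants: 12 hex-1-en-5-yne
Product: 14 (1E)-1-iodo-2-methylhexa-1,5-diene, via alkenylalane 13 (not isolated)
Conditions: AlMe3 (2 equiv), Cp2ZrCl2 (20 mol %), CH2Cl2, 0 °C to rt; then I2, THF, −30 °C
Reagents that add atoms: trimethylaluminium, C[Al](C)C; iodine, II
Why: Negishi zirconium-catalysed carboalumination adds methyl and aluminium syn across the terminal alkyne only, and iodinolysis with retention fixes the (E)-geometry of the future C4=C5 bond.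

Step 10
Reactants: 11 oxolane aldehyde; 14 (1E)-1-iodo-2-methylhexa-1,5-diene
Product: 15 (2R,3S)-5-({[tert-butyl(dimethyl)silyl]oxy}methyl)-2-ethynyl-2-[(1R,2E)-1-hydroxy-3-methylhepta-2,6-dien-1-yl]-5-methyloxolan-3-yl (2E)-2-methylbut-2-enoate
Conditions: CrCl2 (6 equiv), NiCl2 (2 mol %), DMSO, rt
Reagents that add atoms: none
Why: Nozaki–Hiyama–Kishi coupling; the alkenylchromium reagent should add under polar Felkin–Anh control (C7–O bond anti to the nucleophile, the slim ethynyl group flanking its trajectory), setting C6 with the alkene geometry retained.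

Step 11
Reactants: 15 allylic alcohol
Product: 16 (2R,3S)-2-{(R)-[(2R,3R)-3-(but-3-en-1-yl)-3-methyloxiran-2-yl](hydroxy)methyl}-5-({[tert-butyl(dimethyl)silyl]oxy}methyl)-2-ethynyl-5-methyloxolan-3-yl (2E)-2-methylbut-2-enoate
Conditions: mCPBA (1.1 equiv), NaHCO3, CH2Cl2, −10 °C
Reagents that add atoms: 3-chloroperoxybenzoic acid, O=C(OO)c1cccc(Cl)c1
Why: Hydroxyl-directed Prilezhaev epoxidation of the only electron-rich trisubstituted alkene; minimised A(1,3) strain between C6–H and the cis methyl on C4 places the hydroxyl on one face and should give the threo epoxy alcohol, setting C4 and C5.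

Step 12
Reactants: 16 epoxy alcohol
Product: 17 spiro α-methylene lactone, (1R,5S,9S)-1-[(2R,3R)-3-(but-3-en-1-yl)-3-methyloxiran-2-yl]-7-({[tert-butyl(dimethyl)silyl]oxy}methyl)-7-methyl-4-methylidene-3-oxo-2,6-dioxaspiro[4.4]nonan-9-yl (2E)-2-methylbut-2-enoate
Conditions: PdCl2 (5 mol %), SnCl2 (5 mol %), PPh3 (10 mol %), CO (7 atm), MeCN, 65 °C
Reagents that add atoms: carbon monoxide, [C-]#[O+]
Why: Palladium-catalysed cyclocarbonylation of a homopropargylic alcohol; an alkoxycarbonyl–palladium species formed at the C6 hydroxyl adds across the alkyne in a 5-exo-dig sense and protonolysis releases the α-methylene-γ-lactone without touching a stereocentre.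

Step 13
Reactants: 17 spiro lactone silyl ether
Product: 18 the corresponding 7-(hydroxymethyl) spiro lactone
Conditions: HF·pyridine, pyridine, THF, 0 °C to rt
Reagents that add atoms: none
Why: Fluoride-mediated desilylation of the primary silyl ether under buffered conditions that should spare the epoxide, the lactone and the ester.

Step 14
Reactants: 18 primary alcohol
Product: 19 the corresponding 2,6-dioxaspiro[4.4]nonane-7-carboxylic acid
Conditions: TEMPO (20 mol %), PhI(OAc)2 (2.5 equiv), MeCN/H2O (1:1), rt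
Reagents that add atoms: water, O
Why: TEMPO/PhI(OAc)2 oxidation of the primary alcohol through the aldehyde hydrate to the acid; the electron-poor and terminal alkenes and the epoxide are inert.

Step 15
Reactants: 19 carboxylic acid
Product: 20 acid aldehyde, 1-[(2R,3R)-3-methyl-3-(3-oxopropyl)oxiran-2-yl] analogue of 19
Conditions: OsO4 (2 mol %), NaIO4 (2.2 equiv), 2,6-lutidine, dioxane/H2O (3:1), 0 °C to rt
Reagents that add atoms: osmium tetroxide (oxygen carrier), O=[Os](=O)(=O)=O; sodium periodate (terminal oxygen source), [Na+].[O-][I](=O)(=O)=O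
Why: Lemieux–Johnson oxidation of the only unconjugated alkene; the α-methylene lactone and the tiglate are electron-poor and react much more slowly with OsO4.

Step 16
Reactants: 20 acid aldehyde
Product: 21 1,3-dioxoisoindolin-2-yl ester of 20 (redox-active ester aldehyde)
Conditions: N-hydroxyphthalimide, DIC, DMAP (5 mol %), CH2Cl2, 0 °C to rt
Reagents that add atoms: N-hydroxyphthalimide, O=C1c2ccccc2C(=O)N1O
Why: Carbodiimide (Steglich-type) esterification of the tertiary acid gives the redox-active ester; the aldehyde is inert.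

Step 17
Reactants: 21 redox-active ester aldehyde
Product: 22 target, (4R,5R,6R,7S,8S,10R)-4,5:7,10-diepoxy-1-oxo-8-[(2E)-2-methylbut-2-enoyloxy]germacr-11(13)-en-12,6-olide
Conditions: 3-(2,6-diisopropylphenyl)-5,6,7,8-tetrahydro-4H-cyclohepta[d]thiazol-3-ium perchlorate (20 mol %), Cs2CO3 (20 mol %), degassed DMSO, 60 °C, syringe-pump addition of 21 to 0.002 M
Reagents that add atoms: none
Why: Proposed new method: the thiazolylidene adds to the C1 aldehyde to give a Breslow intermediate whose enolate form transfers one electron to the N-acyloxyphthalimide of the same molecule; loss of phthalimide anion and CO2 leaves the tertiary α-oxy radical at C10 beside the carbene-bound ketyl radical, and radical–radical recombination followed by release of the carbene gives the C1 ketone. The closest known reaction is the intermolecular NHC-catalysed decarboxylative radical acylation of aliphatic aldehydes with tertiary N-acyloxyphthalimides, which has not been used to close a medium ring. The step closes the ten-membered carbocycle (a nine-membered oxacycle through the ring oxygen) by end-to-end collapse of a biradical, with no alkene acceptor and hence no exo/endo choice. The new stereocentre C10 arises from a planar radical and is fixed as R by C7, because the C1–C6 tether can reach C10 only on the oxolane face that carries C6, so both epimers of 21 converge. Cyclisation must beat intermolecular coupling, hydrogen abstraction and Giese addition to the methylene lactone; high dilution, the birth of both radicals in one molecule and the strained 5-endo path from C10 to C13 should secure this.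

Compound list
1 | ethyl glyoxylate (ethyl 2-oxoacetate) | CCOC(=O)C=O | starting material
2 | 2-methylpropene | CC(C)=C | starting material
3 | ethyl (2S)-2-hydroxy-4-methylpent-4-enoate | C=C(C)C[C@H](O)C(=O)OCC | intermediate
4 | (2S)-2-hydroxy-N-methoxy-N,4-dimethylpent-4-enamide | C=C(C)C[C@H](O)C(=O)N(C)OC | intermediate
5 | (4S)-4-hydroxy-6-methylhepta-1,6-dien-3-one | C=C(C)C[C@H](O)C(=O)C=C | intermediate
6 | (3S,4S)-3-ethynyl-6-methylhepta-1,6-diene-3,4-diol | C=C(C)C[C@H](O)[C@@](C#C)(C=C)O | intermediate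
7 | (3S,4S)-3-ethynyl-3-hydroxy-6-methylhepta-1,6-dien-4-yl (2E)-2-methylbut-2-enoate | C=C(C)C[C@H](OC(=O)/C(C)=C/C)[C@@](C#C)(C=C)O | intermediate
8 | (2S,3S)-3-ethynyl-3-hydroxy-1-(2-methyloxiran-2-yl)pent-4-en-2-yl (2E)-2-methylbut-2-enoate, both oxirane epimers, not isolated | CC1(CO1)C[C@H](OC(=O)/C(C)=C/C)[C@@](C#C)(C=C)O | intermediate
9 | (2S,3S)-2-ethenyl-2-ethynyl-5-(hydroxymethyl)-5-methyloxolan-3-yl (2E)-2-methylbut-2-enoate, both C5 epimers | OCC1(C)C[C@H](OC(=O)/C(C)=C/C)[C@@](C#C)(C=C)O1 | intermediate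
10 | (2S,3S)-5-({[tert-butyl(dimethyl)silyl]oxy}methyl)-2-ethenyl-2-ethynyl-5-methyloxolan-3-yl (2E)-2-methylbut-2-enoate, both C5 epimers | CC(C)(C)[Si](C)(C)OCC1(C)C[C@H](OC(=O)/C(C)=C/C)[C@@](C#C)(C=C)O1 | intermediate
11 | (2S,3S)-5-({[tert-butyl(dimethyl)silyl]oxy}methyl)-2-ethynyl-2-formyl-5-methyloxolan-3-yl (2E)-2-methylbut-2-enoate, both C5 epimers | CC(C)(C)[Si](C)(C)OCC1(C)C[C@H](OC(=O)/C(C)=C/C)[C@@](C#C)(C=O)O1 | intermediate
12 | hex-1-en-5-yne | C=CCCC#C | starting material
13 | dimethyl[(1E)-2-methylhexa-1,5-dien-1-yl]alumane, not isolated | C=CCC/C(C)=C/[Al](C)C | intermediate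
14 | (1E)-1-iodo-2-methylhexa-1,5-diene | C=CCC/C(C)=C/I | intermediate
15 | (2R,3S)-5-({[tert-butyl(dimethyl)silyl]oxy}methyl)-2-ethynyl-2-[(1R,2E)-1-hydroxy-3-methylhepta-2,6-dien-1-yl]-5-methyloxolan-3-yl (2E)-2-methylbut-2-enoate, both C5 epimers | C=CCC/C(C)=C/[C@@H](O)[C@@]1(C#C)OC(C)(CO[Si](C)(C)C(C)(C)C)C[C@@H]1OC(=O)/C(C)=C/C | intermediate
16 | (2R,3S)-2-{(R)-[(2R,3R)-3-(but-3-en-1-yl)-3-methyloxiran-2-yl](hydroxy)methyl}-5-({[tert-butyl(dimethyl)silyl]oxy}methyl)-2-ethynyl-5-methyloxolan-3-yl (2E)-2-methylbut-2-enoate, both C5 epimers | C=CCC[C@@]1(C)O[C@@H]1[C@@H](O)[C@@]2(C#C)OC(C)(CO[Si](C)(C)C(C)(C)C)C[C@@H]2OC(=O)/C(C)=C/C | intermediate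
17 | (1R,5S,9S)-1-[(2R,3R)-3-(but-3-en-1-yl)-3-methyloxiran-2-yl]-7-({[tert-butyl(dimethyl)silyl]oxy}methyl)-7-methyl-4-methylidene-3-oxo-2,6-dioxaspiro[4.4]nonan-9-yl (2E)-2-methylbut-2-enoate, both C7 epimers | C=C1C(=O)O[C@H]([C@H]2O[C@]2(C)CCC=C)[C@@]12[C@@H](OC(=O)/C(C)=C/C)CC(C)(CO[Si](C)(C)C(C)(C)C)O2 | intermediate
18 | (1R,5S,9S)-1-[(2R,3R)-3-(but-3-en-1-yl)-3-methyloxiran-2-yl]-7-(hydroxymethyl)-7-methyl-4-methylidene-3-oxo-2,6-dioxaspiro[4.4]nonan-9-yl (2E)-2-methylbut-2-enoate, both C7 epimers | C=C1C(=O)O[C@H]([C@H]2O[C@]2(C)CCC=C)[C@@]12[C@@H](OC(=O)/C(C)=C/C)CC(C)(CO)O2 | intermediate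
19 | (1R,5S,9S)-1-[(2R,3R)-3-(but-3-en-1-yl)-3-methyloxiran-2-yl]-7-methyl-4-methylidene-9-{[(2E)-2-methylbut-2-enoyl]oxy}-3-oxo-2,6-dioxaspiro[4.4]nonane-7-carboxylic acid, both C7 epimers | C=C1C(=O)O[C@H]([C@H]2O[C@]2(C)CCC=C)[C@@]12[C@@H](OC(=O)/C(C)=C/C)CC(C)(C(=O)O)O2 | intermediate
20 | (1R,5S,9S)-7-methyl-4-methylidene-9-{[(2E)-2-methylbut-2-enoyl]oxy}-1-[(2R,3R)-3-methyl-3-(3-oxopropyl)oxiran-2-yl]-3-oxo-2,6-dioxaspiro[4.4]nonane-7-carboxylic acid, both C7 epimers | C=C1C(=O)O[C@H]([C@H]2O[C@]2(C)CCC=O)[C@@]12[C@@H](OC(=O)/C(C)=C/C)CC(C)(C(=O)O)O2 | intermediate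
21 | 1,3-dioxoisoindolin-2-yl ester of acid 20, both C7 epimers | C=C1C(=O)O[C@H]([C@H]2O[C@]2(C)CCC=O)[C@@]12[C@@H](OC(=O)/C(C)=C/C)CC(C)(C(=O)ON3C(=O)c4ccccc4C3=O)O2 | intermediate
22 | CNP0281419.1, (4R,5R,6R,7S,8S,10R)-4,5:7,10-diepoxy-1-oxo-8-[(2E)-2-methylbut-2-enoyloxy]germacr-11(13)-en-12,6-olide | C=C1C(=O)O[C@@H]2[C@H]3O[C@]3(C)CCC(=O)[C@@]3(C)C[C@H](OC(=O)/C(C)=C/C)[C@@]12O3 | target

Total step count: 17. Longest linear sequence: 16 steps (steps 1–8 and 10–17).

Steps most likely to fail

Step 17 (Proposed new method). What may go wrong: oligomerisation through intermolecular radical coupling, quenching of the C10 radical by hydrogen abstraction, or consumption of the methylene lactone by Michael-type addition under the basic carbene conditions. The fallback uses known chemistry and closes the ring at C5–C6 instead. It sets out from 9 and 14. Alcohol 9 would be oxidised (TEMPO, PhI(OAc)2) to (4S,5S)-5-ethenyl-5-ethynyl-2-methyl-4-{[(2E)-2-methylbut-2-enoyl]oxy}oxolane-2-carboxylic acid F1 and esterified (N-hydroxyphthalimide, DIC) to its 1,3-dioxoisoindolin-2-yl ester F2. Iodide 14 would be cleaved (OsO4, NaIO4) to (4E)-5-iodo-4-methylpent-4-enal F3. The intermolecular NHC-catalysed decarboxylative radical acylation of F3 with F2 (same catalyst, Cs2CO3, DMSO) should give the ketone (2S,3S,5R)-2-ethenyl-2-ethynyl-5-[(4E)-5-iodo-4-methylpent-4-enoyl]-5-methyloxolan-3-yl (2E)-2-methylbut-2-enoate F4, whose C10 epimer with the acyl group cis to the vinyl group would be separated. Lemieux–Johnson cleavage of the vinyl group should give the 2-formyl analogue F5. An intramolecular Nozaki–Hiyama–Kishi reaction (CrCl2, NiCl2, DMSO, high dilution) should then close the ring to the macrocyclic allylic alcohol F6 (C1 ketone, (E)-C4=C5, C6 carbinol, C7 ethynyl). Hydroxyl-directed mCPBA epoxidation should give the 4,5-epoxide F7, and cyclocarbonylation as in step 12 would return to the route at 22.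

Step 12. What may go wrong: opening or rearrangement of the acid-sensitive epoxy alcohol by the Lewis-acidic PdCl2/SnCl2 system before carbonylation is complete. The fallback sets out from 16. Hydrostannation (Bu3SnH, Mo(CO)3(CNtBu)3 cat.) should give the internal alkenylstannane F8, the 2-[1-(tributylstannyl)ethenyl] analogue of 16. Iododestannylation (I2, CH2Cl2, 0 °C) should give the 2-(1-iodoethenyl) analogue F9. Alkoxycarbonylation under neutral-to-basic conditions (Pd(PPh3)4, CO 1 atm, Et3N, MeCN) would return to the route at 17.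

Step 10. What may go wrong: poor facial selectivity at C6 if a chelated transition state competes with the Felkin–Anh one. The fallback sets out from 15 (as its C6 epimer mixture). Oxidation with Dess–Martin periodinane should give the enone (2S,3S)-5-({[tert-butyl(dimethyl)silyl]oxy}methyl)-2-ethynyl-5-methyl-2-[(2E)-3-methylhepta-2,6-dienoyl]oxolan-3-yl (2E)-2-methylbut-2-enoate F10. Reduction with Zn(BH4)2 (Et2O, −20 °C) should proceed through a chelate between the ketone and the ring oxygen with hydride delivered from the ethynyl face, returning to the route at 15 as the 6R epimer.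

Further compounds
F1 | step 17 | (4S,5S)-5-ethenyl-5-ethynyl-2-methyl-4-{[(2E)-2-methylbut-2-enoyl]oxy}oxolane-2-carboxylic acid, both C2 epimers | OC(=O)C1(C)C[C@H](OC(=O)/C(C)=C/C)[C@@](C#C)(C=C)O1
F2 | step 17 | 1,3-dioxoisoindolin-2-yl ester of F1 | O=C(ON1C(=O)c2ccccc2C1=O)C3(C)C[C@H](OC(=O)/C(C)=C/C)[C@@](C#C)(C=C)O3
F3 | step 17 | (4E)-5-iodo-4-methylpent-4-enal | O=CCC/C(C)=C/I
F4 | step 17 | (2S,3S,5R)-2-ethenyl-2-ethynyl-5-[(4E)-5-iodo-4-methylpent-4-enoyl]-5-methyloxolan-3-yl (2E)-2-methylbut-2-enoate | O=C(CC/C(C)=C/I)[C@@]1(C)C[C@H](OC(=O)/C(C)=C/C)[C@@](C#C)(C=C)O1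
F5 | step 17 | (2S,3S,5R)-2-ethynyl-2-formyl-5-[(4E)-5-iodo-4-methylpent-4-enoyl]-5-methyloxolan-3-yl (2E)-2-methylbut-2-enoate | O=C(CC/C(C)=C/I)[C@@]1(C)C[C@H](OC(=O)/C(C)=C/C)[C@@](C#C)(C=O)O1
F6 | step 17 | macrocyclic allylic alcohol: 7-ethynyl-6-hydroxy-7,10-epoxy-1-oxogermacr-4(E)-en-8-yl (2E)-2-methylbut-2-enoate, configured as 22 at C6, C7, C8, C10 | O[C@@H]1/C=C(\C)CCC(=O)[C@@]2(C)C[C@H](OC(=O)/C(C)=C/C)[C@]1(C#C)O2
F7 | step 17 | 4,5-epoxide of F6, configured as 22 at C4–C8 and C10 | O[C@@H]1[C@H]3O[C@]3(C)CCC(=O)[C@@]2(C)C[C@H](OC(=O)/C(C)=C/C)[C@]1(C#C)O2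
F8 | step 12 | 2-[1-(tributylstannyl)ethenyl] analogue of 16 | C=CCC[C@@]1(C)O[C@@H]1[C@@H](O)[C@@]2(C(=C)[Sn](CCCC)(CCCC)CCCC)OC(C)(CO[Si](C)(C)C(C)(C)C)C[C@@H]2OC(=O)/C(C)=C/C
F9 | step 12 | 2-(1-iodoethenyl) analogue of 16 | C=CCC[C@@]1(C)O[C@@H]1[C@@H](O)[C@@]2(C(=C)I)OC(C)(CO[Si](C)(C)C(C)(C)C)C[C@@H]2OC(=O)/C(C)=C/C
F10 | step 10 | (2S,3S)-5-({[tert-butyl(dimethyl)silyl]oxy}methyl)-2-ethynyl-5-methyl-2-[(2E)-3-methylhepta-2,6-dienoyl]oxolan-3-yl (2E)-2-methylbut-2-enoate | C=CCC/C(C)=C/C(=O)[C@@]1(C#C)OC(C)(CO[Si](C)(C)C(C)(C)C)C[C@@H]1OC(=O)/C(C)=C/C
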